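The fraction of the charge per minute is the unit of this reckoning: the flask asked about is read here by its rate, not by its concentrations.

| setting | north-west | north | flask |
|---|---|---|---|
| starting material | 0.76 M | 0.76 M | 0.76 M |
| second substrate | 0.38 M | 0.38 M | 0.380 M |
| free catalyst | 38 mM | 76 mM | 38 mM |
| temperature | 90 °C | 90 °C | 90 °C |
| remark | the very flask that is asked about, followed so far | run made earlier |  |
| time |  |  | 1.0 h |

| run | time / min | target / % |
|---|---|---|
| north-west | 6.00 | 29.1 |
| north-west | 15.0 | 28.8 |
| north-west | 20.0 | 22.5 |
| north-west | 30.0 | 21.3 |
| north-west | 40.0 | 23.2 |
| north-west | 50.0 | 21.4 |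
| north | 0.667 | 10.0 |
| north | 2.00 | 24.5 |
| north | 3.00 | 33.2 |
| north | 5.00 | 38.4 |
| north | 8.00 | 34.6 |
| north | 10.0 | 30.5 |
| north | 12.0 | 30.4 |

(each reading ± 1 percentage point)

- Tuesday's: at 1.0 h take out 90% of the target then present, then wait 30 min
- Saturday's: at 1.0 h add free catalyst, 100% of the amount charged, then wait 30 min
- Friday's: change nothing and wait 30 min more
- Thursday's: at 1.0 h raise the temperature by 25 K, then wait 30 min

- target, in percent of the starting material first charged, at 1.0 h
- the option that brings most further target ("none" if no option brings more than 2 percentage points) (Tuesday's / Saturday's / Friday's / Thursday's / none)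
- target present, with what was taken out counted in, in percent of the starting material first charged, after Tuesday's
- target present, with what was taken out counted in, in percent of the starting material first charged, after Saturday's

- target taken out counts as made
- the earlier runs do not show what temperature does; that part of a forecast is a guess
- additions bring no volume worth counting

The first reading of the north run shows 10.0% target after 0.667 min, so that run starts at about 0.150 min⁻¹ of the charge. The north-west flask holds half that catalyst, and if the rate follows the catalyst, it starts at 0.0750 min⁻¹. The clearing time, the time in which the start rate would use up the whole charge, 13.3 min, is the quantity carried forward.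

One slowing that can be reckoned from these readings is the falling charge. Treated as pseudo-first-order with nothing else slowing it, the rate at 6.00 min is reckoned at 0.637 of its start, with 36.2% of the charge reckoned as turned into target. The reading there is 29.1%, lower than that, a further factor of 0.804, so target is also being lost or made more slowly.

Accumulated to 1.0 h, that reckoned slowing leaves a rate factor of 0.0111, because the clearing time is much shorter than 1.0 h. This reckoning therefore expects a flat level even with working catalyst, and it takes the readings' mean of 22.1% for now. Friday's has less than 2 percentage points of charge to draw on, while Tuesday's stays open.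

The forecast gives 22%, best none, 22.3% after Tuesday's and 16% after Saturday's, and it holds the flat level to be there “most likely because the catalyst has died”. This reckoning shares its level but not that ground.

The flask gives 21.8%, best Thursday's, 34.4% after Tuesday's (a gain of 13 points) and 21.8% after Saturday's. Thursday's brings 21 points.

    starting material + free catalyst ⇌ catalyst intermediate A (K = 0.550 M⁻¹, k = 7.00 M⁻¹ min⁻¹, Ea = 78.0 kJ mol⁻¹, ΔH = −12.0 kJ mol⁻¹)
    catalyst intermediate A → free catalyst + target (k = 210 min⁻¹, Ea = 86.0 kJ mol⁻¹)
    second substrate + free catalyst ⇌ catalyst intermediate B (K = 9.20 M⁻¹, k = 44.0 M⁻¹ min⁻¹, Ea = 41.0 kJ mol⁻¹, ΔH = −3.00 kJ mol⁻¹)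
    catalyst intermediate B → free catalyst + second product (k = 1.50 min⁻¹, Ea = 104 kJ mol⁻¹)
    starting material → uncatalysed product (k = 0.0720 min⁻¹, Ea = 120 kJ mol⁻¹)
    target + free catalyst ⇌ isomer of the product + free catalyst, rate k6*[free catalyst]*[target] forward; the back reaction follows from the equilibrium constant (K = 1.80, k = 4.60 M⁻¹ min⁻¹, Ea = 72.0 kJ mol⁻¹, ΔH = −68.0 kJ mol⁻¹)
    (constants at 90 °C)

In this flask, the clearing time of 13.3 min lies well inside 1.0 h, and at 60.0 min starting material stands at 0% beside free catalyst at 100% of the catalyst charged. The relaxation half-life of target and isomer of the product, 2.55 min with both directions counted, is far shorter than 1.0 h, and the flask holds 39.2% isomer of the product beside 21.8% target.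

For the neighbour with 0.15 M of free catalyst, the same scaling gives a clearing time of 3.38 min, a quarter of this flask's and much shorter than 1.0 h. Computed, that neighbour ends with 0% starting material, 31.4% target and 12.1% uncatalysed product.

Readings and results are calculated from invented constants; the scatter is artificial.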